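**Plan**

1. Retrosynthetic cuts: the side chain at C13–C16 and C14–C15 (alkyne carboalumination, then formaldehyde) and at C9–C11 (addition to a C9 ketone); the C8 carbinol back to a C8 ketone masked as a dioxolane; C3–Br back to a C3 ketone; ring A at C1–C10 and C2–C3, which releases C1–C2 as methyl acrylate; C4–C5 by an Ireland–Claisen transform.
2. Forward order: ring B is 2-methylcyclohex-2-enone; C4 and C3 are attached to C5 by a [3,3] shift; C8 and C9 are oxidised to the α-keto ketal 12; ring A is annulated in one operation; then Br at C3, the side chain at C9, the carbinol at C8 and the 13E allylic alcohol.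
3. Feature that makes the annulation possible: in 12 the ring B ketone C9 lies between the dioxolane carbon C8 (no hydrogen) and C10 (its only α-CH, carrying the future angular methyl), and the C3 methyl ester hangs from C5 through the quaternary C4. Donor C10 and acceptor C3 are therefore 1,4-related and can close ring A around a two-carbon Michael acceptor.
4. Stereochemistry: absolute configuration comes from one CBS reduction (C9–O) and is relayed to C5 by the suprafacial [3,3] shift; C10 follows from C5 in the stereoconvergent annulation (both C10 epimers of 12 pass through one enolate); C3 by axial hydrogen delivery to a radical; C9 by enolate protonation; C8 by epoxidation anti to the C10 methyl; 13E by syn-carbometalation.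

Key step: step 9

Remark: labdane numbering is used for all intermediates (ring A = C1–C5 and C10, ring B = C5–C10). The target is read as the (3R,5S,8S,9S,10R,13E) isomer, a trans-fused decalin of the ent-labdane series, and in every bicyclic intermediate H-5 is anti to the C10 methyl. Compounds 1, 3, 13 and 19 are taken as commercial.

**Step 1**
Reactants: 1 2-methylcyclohex-2-en-1-one
Product: 2 (R)-2-methylcyclohex-2-en-1-ol
Conditions: (S)-2-methyl-CBS-oxazaborolidine (10 mol%), BH3·SMe2, THF, −20 °C; MeOH, aq. NH4Cl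
Reagents that add atoms: none
Why: CBS reduction: with the α-methyl alkenyl arm acting as the large group, the (S)-catalyst should give 1,2-reduction to the (R)-allylic alcohol, the only source of absolute configuration in the route.

**Step 2**
Reactants: 2 (R)-2-methylcyclohex-2-en-1-ol; 3 isobutyryl chloride
Product: 4 (R)-2-methylcyclohex-2-en-1-yl 2-methylpropanoate
Conditions: Et3N, DMAP (cat.), CH2Cl2, 0 °C
Reagents that add atoms: none
Why: Standard O-acylation of a secondary allylic alcohol; the carbinol centre is not touched.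

**Step 3**
Reactants: 4 (R)-2-methylcyclohex-2-en-1-yl 2-methylpropanoate
Product: 7 2-methyl-2-[(1S)-2-methylcyclohex-2-en-1-yl]propanoic acid, via silyl ketene acetal 5 (not isolated), via trimethylsilyl ester 6 (not isolated)
Conditions: LiN(i-Pr)2, Me3SiCl, THF, −78 °C → 60 °C; then 1 M HCl
Reagents that add atoms: none
Why: Ireland–Claisen rearrangement: the dimethyl ketene acetal has no E/Z issue and the [3,3] shift is suprafacial on the ring, so the C9–O configuration is relayed to C5 as the C4–C5 bond forms next to the quaternary C4.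

**Step 4**
Reactants: 7 2-methyl-2-[(1S)-2-methylcyclohex-2-en-1-yl]propanoic acid
Product: 8 methyl 2-methyl-2-[(1S)-2-methylcyclohex-2-en-1-yl]propanoate
Conditions: MeI, K2CO3, DMF, 23 °C
Reagents that add atoms: iodomethane, CI
Why: SN2 O-methylation of the carboxylate gives the methyl ester that later serves as the C3 acyl acceptor; no stereocentre is involved.

**Step 5**
Reactants: 8 methyl 2-methyl-2-[(1S)-2-methylcyclohex-2-en-1-yl]propanoate
Product: 9 methyl 2-methyl-2-[(1S)-2-methyl-4-oxocyclohex-2-en-1-yl]propanoate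
Conditions: Rh2(cap)4 [dirhodium tetrakis(caprolactamate)] (1 mol%), t-BuOOH, K2CO3, CH2Cl2, 23 °C
Reagents that add atoms: tert-butyl hydroperoxide, CC(C)(C)OO
Why: Radical allylic oxidation of a 1-methylcyclohexene: hydrogen abstraction should occur at the unhindered ring methylene C8 (the tertiary C5–H is shielded by the neighbouring quaternary carbon) and lead to the β-methyl enone, leaving C5 untouched.

**Step 6**
Reactants: 9 methyl 2-methyl-2-[(1S)-2-methyl-4-oxocyclohex-2-en-1-yl]propanoate
Product: 10 methyl 2-methyl-2-[(8S)-7-methyl-1,4-dioxaspiro[4.5]dec-6-en-8-yl]propanoate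
Conditions: Me3SiOCH2CH2OSiMe3, Me3SiOTf (5 mol%), CH2Cl2, −78 → −20 °C
Reagents that add atoms: 1,2-bis(trimethylsilyloxy)ethane, C[Si](C)(C)OCCO[Si](C)(C)C
Why: Silyl-transfer ketalisation at low temperature is kinetically controlled and should give the dioxolane without moving the C9=C10 double bond towards C5, so the C5 centre survives.

**Step 7**
Reactants: 10 methyl 2-methyl-2-[(8S)-7-methyl-1,4-dioxaspiro[4.5]dec-6-en-8-yl]propanoate
Product: 11 methyl 2-[(6R,7S,8S)-6-hydroxy-7-methyl-1,4-dioxaspiro[4.5]decan-8-yl]-2-methylpropanoate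
Conditions: BH3·THF, THF, 0 °C; then NaOH, H2O2, 0 °C
Reagents that add atoms: hydrogen peroxide, OO
Why: Hydroboration–oxidation: boron goes to the less substituted C9 and syn addition occurs anti to the bulky C5 substituent, giving the C9 alcohol (the C10 configuration set here is erased in step 9); the hindered ester should survive at 0 °C.

**Step 8**
Reactants: 11 methyl 2-[(6R,7S,8S)-6-hydroxy-7-methyl-1,4-dioxaspiro[4.5]decan-8-yl]-2-methylpropanoate
Product: 12 methyl 2-methyl-2-[(7S,8S)-7-methyl-6-oxo-1,4-dioxaspiro[4.5]decan-8-yl]propanoate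
Conditions: Dess–Martin periodinane, NaHCO3, CH2Cl2, 23 °C
Reagents that add atoms: none
Why: Dess–Martin oxidation of the secondary alcohol gives the α-keto ketal whose only enolisable position is C10; epimerisation at C10 is of no consequence.

**Step 9**
Reactants: 12 methyl 2-methyl-2-[(7S,8S)-7-methyl-6-oxo-1,4-dioxaspiro[4.5]decan-8-yl]propanoate; 13 methyl acrylate
Product: 15 methyl 8,8-ethylenedioxy-4,4,10-trimethyl-3,9-dioxo-trans-decalin-2-carboxylate, via Michael adduct 14 (not isolated)
Conditions: KOt-Bu (2.2 equiv), THF, −20 °C; 13 (1.05 equiv, slow addition); → 45 °C; aq. NH4Cl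
Reagents that add atoms: none
Why: KOt-Bu removes the only enolisable hydrogen of 12 (C10–H), so both C10 epimers converge on one tetrasubstituted enolate, which adds to methyl acrylate to forge C1–C10 (adduct 14); the ester enolate at C2 then attacks the pendant C3 methyl ester in a Dieckmann condensation, expelling methoxide, and deprotonation of the β-keto ester 15 drives the sequence. The closest known reaction type is the tandem Michael–Claisen (Michael–Dieckmann) annulation of ketone enolates with acrylates. Ring A closes by a 6-exo-trig acyl substitution of the C2 enolate on the C3 ester carbonyl. The new quaternary centre C10 is controlled by C5: allylic 1,2-strain with the C10 methyl forces the bulky C5 substituent pseudoaxial in the enolate, so the acrylate enters on the opposite face and C1 ends up trans to C4 on ring B, the only arrangement that can close ring A through a diequatorial chair to the trans-decalin. C2 is formed as an epimer and enol mixture and is erased in step 10. Regioselectivity (C10 versus C8) is secured by the C8 dioxolane, and the Claisen step is unambiguous because C9 has no α-hydrogen left and the only six-membered closure open to the C2 enolate is onto C3.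

**Step 10**
Reactants: 15 methyl 8,8-ethylenedioxy-4,4,10-trimethyl-3,9-dioxo-trans-decalin-2-carboxylate
Product: 16 8,8-ethylenedioxy-4,4,10-trimethyl-trans-decalin-3,9-dione
Conditions: LiCl, H2O, DMSO, 150 °C
Reagents that add atoms: none
Why: Krapcho dealkoxycarbonylation: chloride demethylates the β-keto ester and the carboxylate loses CO2, leaving the C3 ketone; the neutral medium spares the dioxolane and no stereocentre is touched.

**Step 11**
Reactants: 16 8,8-ethylenedioxy-4,4,10-trimethyl-trans-decalin-3,9-dione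
Product: 17 3-bromo-8,8-ethylenedioxy-4,4,10-trimethyl-trans-decal-2-en-9-one
Conditions: P(OPh)3, Br2, CH2Cl2, −60 °C; then Et3N, 16; → reflux
Reagents that add atoms: bromine, BrBr
Why: Ketone to vinyl bromide conversion with triphenyl phosphite dibromide: only the C3 ketone has α-hydrogens (at C2), whereas C9 is flanked by two fully substituted carbons and cannot enolise, so the C2=C3 bromoalkene should form selectively.

**Step 12**
Reactants: 17 3-bromo-8,8-ethylenedioxy-4,4,10-trimethyl-trans-decal-2-en-9-one
Product: 18 (3R,5S,10R)-3-bromo-8,8-ethylenedioxy-4,4,10-trimethyl-trans-decalin-9-one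
Conditions: tris(2,2,6,6-tetramethylheptane-3,5-dionato)manganese, Mn(dpm)3 (10 mol%), PhSiH3, t-BuOOH, i-PrOH, 23 °C
Reagents that add atoms: none
Why: Metal-hydride hydrogen-atom-transfer hydrogenation of an alkenyl halide: H• adds to C2, and the α-bromo C3 radical should take its second hydrogen axially on the face away from the C10 and axial C4 methyls, so bromine ends up equatorial and cis to the C10 methyl (the more stable epimer) with the C–Br bond kept.

**Step 13**
Reactants: 18 (3R,5S,10R)-3-bromo-8,8-ethylenedioxy-4,4,10-trimethyl-trans-decalin-9-one; 19 (4-bromobut-1-yn-1-yl)trimethylsilane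
Product: 21 3-bromo-8,8-ethylenedioxy-9-hydroxy-4,4,10-trimethyl-9-[4-(trimethylsilyl)but-3-yn-1-yl]-trans-decalin, via Grignard reagent 20 (not isolated)
Conditions: 19, Mg, THF; CeCl3, THF, −78 °C; then 18, −78 → 0 °C; aq. NH4Cl
Reagents that add atoms: none
Why: Organocerium (Grignard/CeCl3) 1,2-addition to a hindered, non-enolisable ketone, helped by chelation to the α-ketal oxygen; attack should come axially on the face away from the C10 methyl, but the new C9 centre is not needed later.

**Step 14**
Reactants: 21 3-bromo-8,8-ethylenedioxy-9-hydroxy-4,4,10-trimethyl-9-[4-(trimethylsilyl)but-3-yn-1-yl]-trans-decalin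
Product: 23 3-bromo-4,4,10-trimethyl-9-[4-(trimethylsilyl)but-3-yn-1-ylidene]-trans-decalin-8-one, via alkylidene ketal 22 (not isolated)
Conditions: SOCl2, pyridine, CH2Cl2, −10 °C; then 1 M HCl, THF, 23 °C
Reagents that add atoms: water, O
Why: Dehydration of the tertiary alcohol can only go towards C11 because C8 and C10 carry no hydrogen, and hydrolysis of the now allylic dioxolane gives the C8 enone; the E/Z mixture converges in step 15.

**Step 15**
Reactants: 23 3-bromo-4,4,10-trimethyl-9-[4-(trimethylsilyl)but-3-yn-1-ylidene]-trans-decalin-8-one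
Product: 24 (3R,5S,9S,10R)-3-bromo-14-(trimethylsilyl)-15,16,17-trinorlabd-13-yn-8-one
Conditions: [(Ph3P)CuH]6 (5 mol%), PhSiH3, toluene, 23 °C; then 1 M HCl work-up
Reagents that add atoms: none
Why: Copper hydride conjugate reduction of the α-alkylidene ketone puts hydride on C11, and protonation at C9 from the face away from the C10 methyl (also the thermodynamic outcome, with the side chain equatorial) sets C9.

**Step 16**
Reactants: 24 (3R,5S,9S,10R)-3-bromo-14-(trimethylsilyl)-15,16,17-trinorlabd-13-yn-8-one
Product: 25 3-bromo-14-(trimethylsilyl)-15,16-dinorlabd-8(17)-en-13-yne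
Conditions: Ph3PCH3Br, KOt-Bu, toluene, 23 → 70 °C
Reagents that add atoms: methyltriphenylphosphonium bromide, C[P+](c1ccccc1)(c1ccccc1)c1ccccc1.[Br-]
Why: Wittig methylenation of the C8 ketone; C9 is already the preferred epimer and the equatorial bromide has no anti-periplanar hydrogen for elimination.

**Step 17**
Reactants: 25 3-bromo-14-(trimethylsilyl)-15,16-dinorlabd-8(17)-en-13-yne
Product: 26 3-bromo-8,17-epoxy-14-(trimethylsilyl)-15,16-dinorlabd-13-yne
Conditions: mCPBA, NaHCO3, CH2Cl2, 0 °C
Reagents that add atoms: 3-chloroperbenzoic acid, OOC(=O)c1cccc(Cl)c1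
Why: Prilezhaev epoxidation of the 1,1-disubstituted alkene from the face away from the axial C10 methyl places oxygen equatorial at C8; the silyl alkyne is inert to peracid.

**Step 18**
Reactants: 26 3-bromo-8,17-epoxy-14-(trimethylsilyl)-15,16-dinorlabd-13-yne
Product: 27 (3R,5S,8S,9S,10R)-3-bromo-14-(trimethylsilyl)-15,16-dinorlabd-13-yn-8-ol
Conditions: LiAlH4, THF, 0 °C
Reagents that add atoms: none
Why: Hydride opens the spiro-epoxide at its CH2 terminus (SN2), which becomes the axial C8 methyl and leaves the equatorial tertiary alcohol; the equatorial neopentyl bromide should not be displaced.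

**Step 19**
Reactants: 27 (3R,5S,8S,9S,10R)-3-bromo-14-(trimethylsilyl)-15,16-dinorlabd-13-yn-8-ol
Product: 28 (3R,5S,8S,9S,10R)-3-bromo-15,16-dinorlabd-13-yn-8-ol
Conditions: K2CO3, MeOH, 23 °C
Reagents that add atoms: none
Why: Methanolysis of the alkynyl–silicon bond frees the terminal alkyne without touching the bromide or the carbinol.

**Step 20**
Reactants: 28 (3R,5S,8S,9S,10R)-3-bromo-15,16-dinorlabd-13-yn-8-ol
Product: 31 (3R,5S,8S,9S,10R,13E)-3-bromolabd-13-ene-8,15-diol, via alkenylalane 29 (not isolated), via lithium alanate 30 (not isolated)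
Conditions: AlMe3, Cp2ZrCl2 (25 mol%), CH2Cl2, 0 → 23 °C; then n-BuLi, THF, −78 °C; (CH2O)n, 23 °C; aq. potassium sodium tartrate
Reagents that add atoms: trimethylaluminium, C[Al](C)C; formaldehyde (from paraformaldehyde), C=O
Why: Negishi zirconium-catalysed carboalumination adds methyl and aluminium syn across the terminal alkyne (methyl to C13), and the alanate is hydroxymethylated with retention, so the 13E trisubstituted alkene follows from the syn addition.

**Compound list**

1 | 2-methylcyclohex-2-en-1-one | CC1=CCCCC1=O | starting material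
2 | (R)-2-methylcyclohex-2-en-1-ol | O[C@@H]1CCCC=C1C | intermediate
3 | isobutyryl chloride (2-methylpropanoyl chloride) | CC(C)C(Cl)=O | starting material
4 | (R)-2-methylcyclohex-2-en-1-yl 2-methylpropanoate | CC(C)C(=O)O[C@@H]1CCCC=C1C | intermediate
5 | silyl ketene acetal of 4, trimethyl({2-methyl-1-[(1R)-2-methylcyclohex-2-en-1-yl]oxyprop-1-en-1-yl}oxy)silane | CC(C)=C(O[Si](C)(C)C)O[C@@H]1CCCC=C1C | intermediate (not isolated)
6 | trimethylsilyl 2-methyl-2-[(1S)-2-methylcyclohex-2-en-1-yl]propanoate | C[Si](C)(C)OC(=O)C(C)(C)[C@H]1CCCC=C1C | intermediate (not isolated)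
7 | 2-methyl-2-[(1S)-2-methylcyclohex-2-en-1-yl]propanoic acid | OC(=O)C(C)(C)[C@H]1CCCC=C1C | intermediate
8 | methyl 2-methyl-2-[(1S)-2-methylcyclohex-2-en-1-yl]propanoate | COC(=O)C(C)(C)[C@H]1CCCC=C1C | intermediate
9 | methyl 2-methyl-2-[(1S)-2-methyl-4-oxocyclohex-2-en-1-yl]propanoate | COC(=O)C(C)(C)[C@H]1CCC(=O)C=C1C | intermediate
10 | methyl 2-methyl-2-[(8S)-7-methyl-1,4-dioxaspiro[4.5]dec-6-en-8-yl]propanoate | COC(=O)C(C)(C)[C@H]1CCC2(OCCO2)C=C1C | intermediate
11 | methyl 2-[(6R,7S,8S)-6-hydroxy-7-methyl-1,4-dioxaspiro[4.5]decan-8-yl]-2-methylpropanoate (OH trans to the C5 side arm, methyl cis to it) | COC(=O)C(C)(C)[C@H]1CCC2(OCCO2)[C@H](O)[C@H]1C | intermediate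
12 | methyl 2-methyl-2-[(7S,8S)-7-methyl-6-oxo-1,4-dioxaspiro[4.5]decan-8-yl]propanoate (α-keto ketal; C10 epimerisable) | COC(=O)C(C)(C)[C@H]1CCC2(OCCO2)C(=O)[C@H]1C | intermediate
13 | methyl acrylate | C=CC(=O)OC | starting material
14 | methyl 3-[(7R,8S)-8-(1-methoxy-2-methyl-1-oxopropan-2-yl)-7-methyl-6-oxo-1,4-dioxaspiro[4.5]decan-7-yl]propanoate (Michael adduct; propanoate arm trans to the C5 side arm) | O=C1[C@](C)(CCC(=O)OC)[C@@H](C(C)(C)C(=O)OC)CCC12OCCO2 | intermediate (not isolated)
15 | methyl 8,8-ethylenedioxy-4,4,10-trimethyl-3,9-dioxo-trans-decalin-2-carboxylate (C5 and C10 as in the target; C2 epimers and enol) | O=C1[C@]2(C)CC(C(=O)OC)C(=O)C(C)(C)[C@H]2CCC13OCCO3 | intermediate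
16 | 8,8-ethylenedioxy-4,4,10-trimethyl-trans-decalin-3,9-dione | O=C1[C@]2(C)CCC(=O)C(C)(C)[C@H]2CCC13OCCO3 | intermediate
17 | 3-bromo-8,8-ethylenedioxy-4,4,10-trimethyl-trans-decal-2-en-9-one | O=C1[C@]2(C)CC=C(Br)C(C)(C)[C@H]2CCC13OCCO3 | intermediate
18 | (3R,5S,10R)-3-bromo-8,8-ethylenedioxy-4,4,10-trimethyl-trans-decalin-9-one (Br equatorial, cis to the C10 methyl) | O=C1[C@]2(C)CC[C@@H](Br)C(C)(C)[C@H]2CCC13OCCO3 | intermediate
19 | (4-bromobut-1-yn-1-yl)trimethylsilane | C[Si](C)(C)C#CCCBr | starting material
20 | [4-(trimethylsilyl)but-3-yn-1-yl]magnesium bromide | C[Si](C)(C)C#CCC[Mg]Br | intermediate (not isolated)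
21 | 3-bromo-8,8-ethylenedioxy-9-hydroxy-4,4,10-trimethyl-9-[4-(trimethylsilyl)but-3-yn-1-yl]-trans-decalin (side chain anti, OH syn to the C10 methyl) | C[Si](C)(C)C#CCC[C@]1(O)[C@]2(C)CC[C@@H](Br)C(C)(C)[C@H]2CCC13OCCO3 | intermediate
22 | 3-bromo-8,8-ethylenedioxy-4,4,10-trimethyl-9-[4-(trimethylsilyl)but-3-yn-1-ylidene]-trans-decalin (E/Z mixture) | C[Si](C)(C)C#CCC=C1[C@]2(C)CC[C@@H](Br)C(C)(C)[C@H]2CCC13OCCO3 | intermediate (not isolated)
23 | 3-bromo-4,4,10-trimethyl-9-[4-(trimethylsilyl)but-3-yn-1-ylidene]-trans-decalin-8-one (E/Z mixture) | C[Si](C)(C)C#CCC=C1[C@]2(C)CC[C@@H](Br)C(C)(C)[C@H]2CCC1=O | intermediate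
24 | (3R,5S,9S,10R)-3-bromo-14-(trimethylsilyl)-15,16,17-trinorlabd-13-yn-8-one (H-9 anti to the C10 methyl) | C[Si](C)(C)C#CCC[C@H]1[C@]2(C)CC[C@@H](Br)C(C)(C)[C@H]2CCC1=O | intermediate
25 | 3-bromo-14-(trimethylsilyl)-15,16-dinorlabd-8(17)-en-13-yne (ring stereocentres as in 24) | C[Si](C)(C)C#CCC[C@H]1[C@]2(C)CC[C@@H](Br)C(C)(C)[C@H]2CCC1=C | intermediate
26 | 3-bromo-8,17-epoxy-14-(trimethylsilyl)-15,16-dinorlabd-13-yne (epoxide oxygen anti to the C10 methyl) | C[Si](C)(C)C#CCC[C@H]1[C@]2(C)CC[C@@H](Br)C(C)(C)[C@H]2CC[C@@]13CO3 | intermediate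
27 | (3R,5S,8S,9S,10R)-3-bromo-14-(trimethylsilyl)-15,16-dinorlabd-13-yn-8-ol | C[Si](C)(C)C#CCC[C@H]1[C@]2(C)CC[C@@H](Br)C(C)(C)[C@H]2CC[C@]1(C)O | intermediate
28 | (3R,5S,8S,9S,10R)-3-bromo-15,16-dinorlabd-13-yn-8-ol | C#CCC[C@H]1[C@]2(C)CC[C@@H](Br)C(C)(C)[C@H]2CC[C@]1(C)O | intermediate
29 | (E)-alkenyl(dimethyl)alane of 28, with the C8 oxygen as its dimethylaluminium alkoxide | C/C(=C\[Al](C)C)CC[C@H]1[C@]2(C)CC[C@@H](Br)C(C)(C)[C@H]2CC[C@]1(C)O[Al](C)C | intermediate (not isolated)
30 | lithium butyl(dimethyl)alkenylalanate derived from 29 | [Li+].CCCC[Al-](C)(C)/C=C(\C)CC[C@H]1[C@]2(C)CC[C@@H](Br)C(C)(C)[C@H]2CC[C@]1(C)O[Al](C)C | intermediate (not isolated)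
31 | (3R,5S,8S,9S,10R,13E)-3-bromolabd-13-ene-8,15-diol | C/C(=C\CO)CC[C@H]1[C@]2(C)CC[C@@H](Br)C(C)(C)[C@H]2CC[C@]1(C)O | target

**Step count and risks**

Total steps: 20. Longest linear sequence: 20 (the route is linear from 1).

Steps most likely to fail:

Step 9. The conjugate addition at the congested C10 enolate carbon may be slow, so that the acrylate oligomerises or a second acrylate adds to the product enolate. Fallback, setting out from 12 and returning at 14: the potassium enolate (KN(SiMe3)2, THF, −78 °C) would be alkylated with allyl iodide, a smaller and irreversible electrophile under the same facial control by C5, to give the C10-allyl ketone F1. Hydroboration with 9-BBN and NaOH/H2O2 would give the primary alcohol F2, TEMPO/PhI(OAc)2 in wet MeCN the acid F3, and MeI/K2CO3 the keto diester 14, which KOt-Bu in THF would close to 15. The two ring A bonds would then be made in separate operations.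

Step 13. The 1,2-addition may be blocked by the two fully substituted neighbours of C9, with β-hydride reduction of the ketone taking over. Fallback, setting out from 18 and returning at 21: Corey–Chaykovsky epoxidation with dimethylsulfonium methylide (trimethylsulfonium iodide, KN(SiMe3)2, THF, 0 °C), a small and irreversible nucleophile, would give the spiro-epoxide F4 with CH2 delivered from the face away from the C10 methyl. Opening at the CH2 terminus with lithiated 1-(trimethylsilyl)propyne (n-BuLi, then BF3·OEt2, THF, −78 °C) would give 21 directly.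

Step 12. Hydrogen delivery to the C3 radical may show poor facial selectivity, or bromine may be lost by over-reduction. Fallback, setting out from 16 and returning at 18: LiBH(s-Bu)3 (THF, −78 °C) would reduce the C3 ketone from the equatorial side to the axial alcohol F5 (C9 is too hindered to react), Tf2O/pyridine would give the triflate F6, and Bu4NBr in toluene would displace it with inversion to the equatorial bromide 18. The C–Br bond would then be made by SN2 rather than the C–H bond by radical transfer; elimination to the C2=C3 alkene would be the competing process to watch.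

**Further compounds**

F1 | step 9 | methyl 2-methyl-2-[(7R,8S)-7-methyl-6-oxo-7-(prop-2-en-1-yl)-1,4-dioxaspiro[4.5]decan-8-yl]propanoate | O=C1[C@](C)(CC=C)[C@@H](C(C)(C)C(=O)OC)CCC12OCCO2
F2 | step 9 | methyl 2-[(7R,8S)-7-(3-hydroxypropyl)-7-methyl-6-oxo-1,4-dioxaspiro[4.5]decan-8-yl]-2-methylpropanoate | O=C1[C@](C)(CCCO)[C@@H](C(C)(C)C(=O)OC)CCC12OCCO2
F3 | step 9 | 3-[(7R,8S)-8-(1-methoxy-2-methyl-1-oxopropan-2-yl)-7-methyl-6-oxo-1,4-dioxaspiro[4.5]decan-7-yl]propanoic acid | O=C1[C@](C)(CCC(O)=O)[C@@H](C(C)(C)C(=O)OC)CCC12OCCO2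
F4 | step 13 | 3-bromo-9,11-epoxy-8,8-ethylenedioxy-4,4,10-trimethyl-9-methylene-derived spiro-epoxide of the trans-decalin (epoxide CH2 anti to the C10 methyl) | C1O[C@]12[C@]3(C)CC[C@@H](Br)C(C)(C)[C@H]3CCC24OCCO4
F5 | step 12 | 8,8-ethylenedioxy-3-hydroxy-4,4,10-trimethyl-trans-decalin-9-one (axial C3 hydroxyl, anti to the C10 methyl) | O=C1[C@]2(C)CC[C@H](O)C(C)(C)[C@H]2CCC13OCCO3
F6 | step 12 | 8,8-ethylenedioxy-4,4,10-trimethyl-9-oxo-trans-decalin-3-yl trifluoromethanesulfonate (axial C3 triflate) | O=C1[C@]2(C)CC[C@H](OS(=O)(=O)C(F)(F)F)C(C)(C)[C@H]2CCC13OCCO3
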